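## Structural features

Compound 30 is an ent-labdane: a trans-fused decalin (ring A = C1–C5 and C10, ring B = C5–C10) whose C9 carries a 3-methylidenepent-4-en-1-yl chain (C11–C16, a 2-alkylbuta-1,3-diene). Six stereocentres (4S,5S,6R,8S,9S,10R) lie along C4–C5–C6 and C8–C9–C10. The quaternary carbons C4 and C10 are 1,3-related with syn-axial methyl groups (C19, C20), and the C17 methyl on C8 is a third axial group on the same face. The oxygen functions (C6 acetate, tertiary C8 hydroxyl, C18 hydroxymethyl on C4) are all equatorial and on the face opposite to C20. Fragile parts are the diene (polymerisation, cycloaddition, acid, dissolving metals, divalent palladium), the tertiary alcohol (dehydration) and the pair C6–OAc/C18–OH (acyl shift to the primary oxygen under base). The real difficulties are the quaternary C10 between C5 and C9, the distinction of methyl from hydroxymethyl on C4, and the equatorial C6 oxygen, which hydride reagents cannot deliver because two axial methyl groups block the face from which hydride would have to arrive. The key step exploits three facts: C10 bears a methyl and C9 a one-carbon branch (C11), so C9=C10 can be the double bond of a β-methyl enal; C5–C8 with the oxygen on C6 is a 2-silyloxydiene; and C4, as a carbon with two identical ester groups, keeps the open-chain precursor achiral, so a chiral Lewis acid alone fixes the absolute configuration.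

## Logic of the disconnections

**30 ⇒ 29 ⇒ 26 + 27.** The O–Si bond on O18 and then the C12–C13 bond are cut. The diene is made last because it tolerates neither dissolving metal nor divalent palladium. The cut falls between the sp3 carbon C12 and the sp2 carbon C13, so the four diene carbons come from the purchasable 27 and 26 needs only a vinyl group on C9. The forward coupling must tolerate a secondary acetate and a free tertiary alcohol, and the final desilylation must be non-basic to prevent acyl shift from O6 to O18.

**26 ⇒ 25 ⇒ 23 ⇒ 22.** The acyl–O6 bond, the C6–H and C7–H bonds, and the C7–O/C8–O bonds of an epoxide are cut back to the C7=C8 bond of an enone. Both ring B carbinols thus derive from one 7-en-6-one. The forward steps must bring oxygen to C8 on the face anti to C20 and must set C6 under thermodynamic control by electron transfer. That requires a substrate free of esters, aldehydes and conjugated dienes at this point.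

**22 ⇒ 21.** The C7=C8 bond is traced to the silyl enol ether C6=C7 by removal of H8. The enol ether is what the cycloaddition delivers, so the ketone is never enolised towards C5. The C8 centre of the cycloadduct is erased, so its configuration need not be controlled.

**21 ⇒ 20 ⇒ 19 ⇒ 18 ⇒ 17 ⇒ 16.** The C19–O bond is restored, then both C4 carbons are returned to the ester level. Two identical esters are simpler than a pre-formed quaternary stereocentre. The forward sequence must tell the equatorial from the axial ester, and it must run while C6 is still masked as the enol ether. Otherwise hydride would reduce a C6 ketone to the axial alcohol, and the esters would not survive the dissolving metal.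

**16 ⇒ 15.** The C11=C12 bond is cut back to the C9 aldehyde. The aldehyde must go directly after the key step: it would not survive hydride, and next to the later enone its C9–H would be vinylogously acidic. The vinyl group is an inert placeholder that already holds C12.

**15 ⇒ 14 (key).** The C5–C10 and C8–C9 bonds are cut. Both rings, the quaternary C10 and the C5, C9 and C10 configurations reduce to an achiral triene. The forward step needs endo/trans-fused folding and catalyst control of the enal face.

**14 ⇒ 13 ⇒ 12 ⇒ 11.** The C11 oxidation level is lowered, the O11 acetate restored and the O6–Si bond cut. An enal cannot be present when the ketone is enolised, so the alcohol is oxidised last. This requires a deprotection and an oxidation that leave a silyl dienol ether intact.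

**11 ⇒ 7 + 8 + 9.** The C7=C8 bond and the C4–C5 bond are cut. One reagent, 8, supplies C5–C7 as both electrophile and latent ylide; 9 supplies C8 and C17. The forward step needs clean alkylation by a tertiary malonate anion and an (E)-selective olefination.

**7 ⇒ 5 + 6.** The C3–C4 bond is cut: plain malonate alkylation, with monoalkylation enforced by excess 6.

**5 ⇒ 4 ⇒ 1.** The acyl–O11 bond, then the C10–C20 and C9–C11 bonds are cut. Both carbons add across a terminal alkyne in one syn-selective operation, so the (E)-trisubstituted alkene that decides the C9/C10 relationship is pure from the start.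

## Other disconnections considered

**Alternative 1:** The cut is C5–C6 and C9–C10 (photocycloaddition) followed by C7–C8 (aldol). Irradiation would add the enol of 3-[3-(tert-butyldimethylsilyloxy)propyl]pentane-2,4-dione A3 across the ring A alkene A2; retro-aldol opening of the cyclobutanol and base-mediated aldol condensation would give the enone A1.
- In favour: it is convergent. C4 arrives with methyl and protected hydroxymethyl already distinguished, which is better than the chosen plan's five steps on the two esters. Three side-chain carbons come with A3, also better. A1 is at the oxidation level of 22, so the ring B endgame would be the same (equal).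
- Against: the two faces of A2 differ only by CH3 versus CH2OSi on C4, so the C4/C10 relationship rests on a weak bias. The required orientation joins the two most substituted carbons (C9 and C10) and is not secured. The 1,5-diketone has two acetyl groups that can each close a cyclohexenone, so the aldol direction is a second regiochemical question. C5 and C9 are left to equilibration. A2 needs its own enantioselective synthesis of a quaternary centre.
- Comparison: the chosen plan ties C5, C9 and C10 to alkene geometry in one suprafacial event and takes chirality from a catalyst. Alternative 1 would be shorter after its key step but less controlled in structure and mechanism (stepwise biradical).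

**Alternative 2:** The cut is C7–C8 and C9–C10. The ring A silyloxydiene A5 would add but-2-ynal A6 under a chiral boron Lewis acid to give A4 with quaternary C10.
- In favour: the bicycle is reached in very few steps and convergently (better on step count to the decalin). The C8=C9 enal of A4 is a direct handle for the C8 oxygen, so no enol-ether oxidation is needed (equal or better). The catalyst has to set only one centre.
- Against: in A5 the silyloxyvinyl group sits between the quaternary C4 and the methyl-bearing C10, so an s-cis, conjugated diene is hard to reach. Its reacting terminus C10 is fully substituted. Enantioselection must distinguish the faces of the diene, which is not bound to the catalyst, with no endo/exo element from a linear alkynal. C5 and C9 would have to be set afterwards in separate operations. The C4 ester problem is the same as in the chosen plan (equal).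
- Comparison: both plans rely on catalysis beyond close precedent. The chosen one gains the entropic help of the tether and delivers three permanent stereocentres at once.

**Alternative 3:** The cut is C4–C5 and C9–C10. Cp2TiCl (trivalent titanium) would open the 2-methyl-2-alkyloxirane of the epoxytriene A8 to the C4 radical, which closes ring A onto C5 and ring B from C10 onto C9, ending as the 8(17)-alkene A7.
- In favour: C18–OH and the C19 methyl come directly, and the C6 oxygen is present from the start (both better than the chosen plan; no ester differentiation, no C6 reduction). The exocyclic alkene maps onto the C8 carbinol in two steps (equal). Conditions are neutral.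
- Against: all configuration is relayed from the single carbinol centre C6 of A8 through a chair–chair folding. The planar C4 radical distinguishes CH3 from CH2O–Ti only by conformational preference. The termination (exocyclic alkene, endocyclic alkene or reduction) is not secured. A8, with two (E)-trisubstituted alkenes, an enantioenriched allylic carbinol and the epoxide, costs about as many steps as 14.
- Comparison: Alternative 3 is probably shorter after the key step and better matched in oxidation pattern. The chosen plan is more predictable in ring fusion (concerted, geometry-controlled) and takes its chirality from a catalyst acting on an achiral precursor.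

Key step: step 8

Remark 1: bicyclic compounds are described with labdane numbering (C1–C10 decalin, C11 on C9, C17 on C8, C18 equatorial and C19 axial on C4, C20 on C10); "syn" and "anti" mean the same or the opposite face as the C20 methyl, and absolute configuration is that of the SMILES strings.

Remark 2: a triisopropylsilyl group is used on the dienol ether in place of a smaller silyl group (a spectator change) because it must survive methanolysis, the cationic boron catalyst and the steps up to the enone.

Remark 3: an enal cannot be present when the ketone is enolised, and neither the C9 aldehyde nor the C4 esters can be present when the enone is made and reduced by dissolving metal; the order of events is set accordingly. The configurations of 14 and 15 were checked against 30 at C5, C9 and C10 and needed no correction.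

Remark 4: 8 and 27 (as a stabilised solution) are taken as purchasable.

## Route

Step 1
Reactants: 1 5-chloropent-1-yne
Product: 4 (E)-6-chloro-3-methylhex-2-en-1-ol, via alkenylalane 2 (not isolated), via lithium aluminate 3 (not isolated)
Conditions: Me3Al (2 equiv), Cp2ZrCl2 (0.25 equiv), CH2Cl2, 0 °C → rt; volatiles removed; n-BuLi, THF–hexane, −78 → 0 °C; (CH2O)n, rt; dil. HCl
Reagents that add atoms: trimethylaluminium, C[Al](C)C; paraformaldehyde (as formaldehyde), C=O
Why: Zirconium-catalysed syn-carboalumination of the terminal alkyne (Negishi carboalumination) puts methyl on the internal carbon and aluminium on the terminal one, so chain and metal are trans; the aluminate 3 adds to formaldehyde with retention and gives the (E)-allylic alcohol. The primary chloride is not touched by the alane at room temperature.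

Step 2
Reactants: 4 (E)-6-chloro-3-methylhex-2-en-1-ol
Product: 5 (E)-6-chloro-3-methylhex-2-en-1-yl acetate
Conditions: Ac2O, pyridine, DMAP (cat.), CH2Cl2, 0 °C → rt
Reagents that add atoms: acetic anhydride, CC(=O)OC(C)=O
Why: DMAP-catalysed acylation; the acetate survives sodium malonates, the Wittig step and silyl triflate/amine, yet can later be removed by methanolysis without harming a triisopropylsilyl enol ether.

Step 3
Reactants: 5 (E)-6-chloro-3-methylhex-2-en-1-yl acetate; 6 dimethyl malonate
Product: 7 dimethyl 2-[(E)-6-acetoxy-4-methylhex-4-en-1-yl]malonate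
Conditions: NaH, 6 (3 equiv), NaI (cat.), DMF, 0 → 70 °C
Reagents that add atoms: none
Why: Malonic ester alkylation (SN2, iodide-assisted) at the primary chloride; excess 6 suppresses dialkylation, and the allylic acetate is not a leaving group without a transition-metal catalyst.

Step 4
Reactants: 7 dimethyl 2-[(E)-6-acetoxy-4-methylhex-4-en-1-yl]malonate; 8 1-chloro-3-(triphenyl-λ5-phosphanylidene)propan-2-one; 9 acetaldehyde
Product: 11 dimethyl 2-[(E)-6-acetoxy-4-methylhex-4-en-1-yl]-2-[(E)-2-oxopent-3-en-1-yl]malonate, via acylmethylene ylide 10 (not isolated)
Conditions: NaH, THF–DMF, 0 °C; 8, NaI (cat.), 50 °C; then 9 (excess), 40 °C, sealed vessel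
Reagents that add atoms: none
Why: The tertiary sodium malonate displaces chloride from the α-chloro ketone ylide 8 (SN2) to give the stabilised ylide 10, whose Wittig reaction with acetaldehyde gives the (E)-enone; the ketone never meets a strong base, so neither self-aldol nor Dieckmann-type attack on the esters can intervene.

Step 5
Reactants: 11 dimethyl 2-[(E)-6-acetoxy-4-methylhex-4-en-1-yl]-2-[(E)-2-oxopent-3-en-1-yl]malonate
Product: 12 dimethyl 2-[(E)-6-acetoxy-4-methylhex-4-en-1-yl]-2-[(1Z,3E)-2-(triisopropylsilyloxy)penta-1,3-dien-1-yl]malonate
Conditions: i-Pr3SiOTf, Et3N, CH2Cl2, −78 → 0 °C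
Reagents that add atoms: triisopropylsilyl trifluoromethanesulfonate, CC(C)[Si](C(C)C)(C(C)C)OS(=O)(=O)C(F)(F)F
Why: Soft enolisation: O-silylation of the enone and removal of a C5 proton by the amine give the cross-conjugated 2-silyloxydiene; the (1Z) geometry is expected because the quaternary C4 avoids allylic strain with the propenyl group, and it places C4 on the outside of the diene as the cycloaddition requires. Esters and the acetate are not enolised by silyl triflate/amine at 0 °C.

Step 6
Reactants: 12 dimethyl 2-[(E)-6-acetoxy-4-methylhex-4-en-1-yl]-2-[(1Z,3E)-2-(triisopropylsilyloxy)penta-1,3-dien-1-yl]malonate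
Product: 13 dimethyl 2-[(E)-6-hydroxy-4-methylhex-4-en-1-yl]-2-[(1Z,3E)-2-(triisopropylsilyloxy)penta-1,3-dien-1-yl]malonate
Conditions: K2CO3, MeOH, 0 °C
Reagents that add atoms: none
Why: Base-catalysed transesterification of the unhindered primary acetate; methyl esters are degenerate in methanol and a triisopropylsilyl enol ether is inert to methanolic carbonate at 0 °C.

Step 7
Reactants: 13 dimethyl 2-[(E)-6-hydroxy-4-methylhex-4-en-1-yl]-2-[(1Z,3E)-2-(triisopropylsilyloxy)penta-1,3-dien-1-yl]malonate
Product: 14 dimethyl 2-[(E)-4-methyl-6-oxohex-4-en-1-yl]-2-[(1Z,3E)-2-(triisopropylsilyloxy)penta-1,3-dien-1-yl]malonate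
Conditions: MnO2 (activated), CH2Cl2, rt
Reagents that add atoms: none
Why: Allylic alcohol oxidation on MnO2 is neutral and heterogeneous, so the acid-sensitive silyloxydiene and the (E) geometry of the trisubstituted alkene are preserved; the enal is made last because it could not survive step 5.

Step 8
Reactants: 14 dimethyl 2-[(E)-4-methyl-6-oxohex-4-en-1-yl]-2-[(1Z,3E)-2-(triisopropylsilyloxy)penta-1,3-dien-1-yl]malonate
Product: 15 dimethyl (5S,8R,9R,10R)-9-formyl-8,10-dimethyl-6-(triisopropylsilyloxy)-trans-decal-6-ene-4,4-dicarboxylate
Conditions: (S)-B-(o-tolyl)oxazaborolidine from (S)-α,α-diphenylprolinol (20 mol%), (CF3SO2)2NH (18 mol%), CH2Cl2, −78 → −40 °C; Et3N quench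
Reagents that add atoms: none
Why: Proposed new method: the oxazaborolidinium ion binds the formyl oxygen of 14 (s-trans enal held by a formyl C–H···O contact) and lowers the LUMO of C9=C10; the nucleophilic terminus C5 of the 2-silyloxydiene bonds to the β-carbon C10 and C8 to the α-carbon C9, either in one asynchronous [4+2] event or stepwise through a silyloxyallyl cation/boron enolate pair, both paths giving the same bonds. The closest known reaction types are the Lewis-acid-promoted intramolecular Diels–Alder (or Mukaiyama–Michael/Michael) reaction of tethered 2-silyloxydienes with enals, which gives angular-methyl decalins, and the oxazaborolidinium-catalysed intermolecular Diels–Alder reaction of 2-silyloxydienes with enals; new here is enantiocontrol on a β,β-disubstituted enal. Ring A is closed through the C1–C4 tether as a six-membered chair by the C5–C10 bond, and ring B is the cyclohexene formed by the cycloaddition itself (C5–C10 and C8–C9). Endo placement of the formyl group, with the tether exo as the (E)-enal demands, sets H5 anti to the C20 methyl (trans fusion, C5 and C10) and, through suprafacial addition to the (E)-alkene, the formyl group on C9 syn to C20. The (E)-propenyl terminus places the C17 methyl syn as well (C8), a centre that step 15 removes. The absolute sense (C5 to the Si face of C10, C8 to the Re face of C9) comes only from the catalyst, which shields one face of the bound enal; the (S) catalyst is proposed from the accepted model for formyl-bound enals, and the mirror-image catalyst is used if the sense proves opposite. The step needs the catalysed path to outrun the uncatalysed one and ring closure to outrun silyl transfer; the gem-diester compresses the tether angle, the triisopropylsilyl group resists transfer, and the low temperature suppresses the background reaction.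

Step 9
Reactants: 15 dimethyl (5S,8R,9R,10R)-9-formyl-8,10-dimethyl-6-(triisopropylsilyloxy)-trans-decal-6-ene-4,4-dicarboxylate
Product: 16 dimethyl 9-ethenyl-8,10-dimethyl-6-(triisopropylsilyloxy)-trans-decal-6-ene-4,4-dicarboxylate (vinyl syn to C20)
Conditions: Ph3PCH3Br, KN(SiMe3)2, THF, −78 → 0 °C
Reagents that add atoms: methyltriphenylphosphonium bromide, C[P+](c1ccccc1)(c1ccccc1)c1ccccc1.[Br-]
Why: Wittig methylenation of the hindered aldehyde with the ylide at low temperature is faster than enolisation towards C9; non-enolisable esters and the silyl enol ether are inert. The vinyl group holds C11–C12 and removes the aldehyde before hydride and enone chemistry.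

Step 10
Reactants: 16 dimethyl 9-ethenyl-8,10-dimethyl-6-(triisopropylsilyloxy)-trans-decal-6-ene-4,4-dicarboxylate
Product: 17 C18 alcohol: methyl ester at C19 (axial), hydroxymethyl at C18 (equatorial)
Conditions: i-Bu2AlH (2.2 equiv), CH2Cl2, −78 → −40 °C; aq. potassium sodium tartrate
Reagents that add atoms: none
Why: Reduction of one of two diastereotopic esters: the axial ester is syn-axial to the C20 methyl and would pass through a very crowded tetrahedral intermediate, whereas the equatorial ester has only the enol-ether oxygen as peri neighbour (its silyl group points towards C7), so hydride should attack C18; this makes C4 stereogenic with the hydroxymethyl group equatorial. The silyl enol ether masks C6 from the hydride and the vinyl group is inert to i-Bu2AlH at low temperature.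

Step 11
Reactants: 17 C18 alcohol with axial C19 methyl ester
Product: 18 C18 triisopropylsilyl ether with axial C19 methyl ester
Conditions: i-Pr3SiOTf, 2,6-lutidine, CH2Cl2, −78 → 0 °C
Reagents that add atoms: triisopropylsilyl trifluoromethanesulfonate, CC(C)[Si](C(C)C)(C(C)C)OS(=O)(=O)C(F)(F)F
Why: Silylation of the neopentyl primary alcohol with a silyl triflate and a hindered pyridine base; triisopropylsilyl is chosen because it does not migrate to the neighbouring C19 oxygen in step 12 and survives lithium in ammonia.

Step 12
Reactants: 18 C18 triisopropylsilyl ether with axial C19 methyl ester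
Product: 19 C19 alcohol (axial hydroxymethyl) with C18 triisopropylsilyl ether
Conditions: LiAlH4, THF, 0 °C → rt; aq. NaOH work-up
Reagents that add atoms: none
Why: LiAlH4 reduces the hindered axial ester to the primary alcohol; the silyl ether, the silyl enol ether and the vinyl group are inert.

Step 13
Reactants: 19 C19 alcohol with C18 triisopropylsilyl ether
Product: 20 C19 O-phenyl thionocarbonate
Conditions: PhOC(S)Cl, pyridine, DMAP (cat.), CH2Cl2, rt
Reagents that add atoms: O-phenyl carbonochloridothioate, S=C(Cl)Oc1ccccc1
Why: DMAP-catalysed acylation of the neopentyl alcohol by the chlorothionoformate; no free alkoxide is generated, which excludes 1,3-silyl migration from O18 to O19.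

Step 14
Reactants: 20 C19 O-phenyl thionocarbonate
Product: 21 4-methyl compound (C19 methyl axial, C18 silyloxymethyl equatorial, C6 silyl enol ether, C9 vinyl)
Conditions: Bu3SnH, AIBN (cat.), toluene, 110 °C
Reagents that add atoms: none
Why: Barton–McCombie deoxygenation: the stannyl radical adds to the thiocarbonyl group, the C19–O bond fragments and the primary radical is reduced by Bu3SnH; the radical has only four-membered or endo closures available onto the vinyl and enol-ether groups. C19 becomes the axial methyl, completing the C4 stereocentre.

Step 15
Reactants: 21 4-methyl silyl enol ether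
Product: 22 7-en-6-one (C9 vinyl syn, C18 triisopropylsilyl ether)
Conditions: Pd(OAc)2 (1.2 equiv), DMSO–MeCN, 45 °C
Reagents that add atoms: none
Why: Saegusa oxidation: Pd(OAc)2 (divalent palladium) converts the silyl enol ether into a C7-bound palladium enolate on the face anti to the C17 methyl, and syn β-hydride elimination of H8 gives the 7-en-6-one; C5 has no β-hydrogen on C4 or C10, so no other enone can form. The C8 centre of the cycloadduct is erased by design; the alkyl silyl ether and the terminal alkene do not react.

Step 16
Reactants: 22 7-en-6-one
Product: 23 7,8-epoxy-6-ketone (epoxide anti to C20)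
Conditions: 30% H2O2, NaOH (aq., cat.), MeOH–THF, 0 °C → rt
Reagents that add atoms: hydrogen peroxide, OO
Why: Weitz–Scheffer epoxidation: hydroperoxide adds to C8 on the face anti to the axial C20 methyl and to the C9 vinyl group, and the enolate closes on the same face, so the epoxide oxygen is anti to C20; this fixes the future C8 hydroxyl equatorial and the C17 methyl axial. The isolated vinyl group is not attacked by a nucleophilic oxidant.

Step 17
Reactants: 23 7,8-epoxy-6-ketone
Product: 25 6,8-diol (both hydroxyls equatorial and anti to C20), via hydroxy ketone 24 (not isolated)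
Conditions: Li, NH3(l)–THF, −78 °C; then MeOH, −78 °C; NH4Cl
Reagents that add atoms: none
Why: Dissolving-metal reduction in two stages: electron transfer to the epoxy ketone cleaves the C7–O bond (C8–O and its configuration are kept) and gives the lithium aldolate/enolate of 24; methanol then releases the ketone, which is reduced by further electron transfer, the C6 carbanion being protonated in its more stable pyramidal form to give the equatorial alcohol anti to C20, the epimer that hydride reagents cannot deliver. The silyl ether and the isolated vinyl group are inert at −78 °C with a limited excess of metal.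

Step 18
Reactants: 25 6,8-diol
Product: 26 6-acetate (C8 hydroxyl free, C18 triisopropylsilyl ether, C9 vinyl)
Conditions: Ac2O, pyridine, DMAP (cat.), CH2Cl2, 0 °C → rt
Reagents that add atoms: acetic anhydride, CC(=O)OC(C)=O
Why: DMAP-catalysed acetylation of the only secondary alcohol; the tertiary C8 hydroxyl is not acylated under these conditions and O18 is protected, so no regiochemical question arises.

Step 19
Reactants: 26 6-acetate with C9 vinyl; 27 2-chlorobuta-1,3-diene
Product: 29 18-O-triisopropylsilyl ether of the target, via alkylborane 28 (not isolated)
Conditions: 9-BBN-H, THF, 0 °C → rt; then 27, Pd(OAc)2 (5 mol%), SPhos (10 mol%), K3PO4 (aq.), THF, 40 °C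
Reagents that add atoms: none
Why: Hydroboration with 9-BBN-H places boron on the terminal carbon C12 of the only alkene; B-alkyl Suzuki–Miyaura coupling of 28 with the alkenyl chloride 27 (oxidative addition to zerovalent palladium bearing an electron-rich biaryl phosphine, transmetalation of the base-activated borane, reductive elimination) forms C12–C13 and delivers the 2-substituted butadiene. No stereocentre is involved; the hindered secondary acetate and the tertiary alcohol tolerate aqueous phosphate at 40 °C.

Step 20
Reactants: 29 18-O-triisopropylsilyl ether of the target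
Product: 30 (4S,5S,6R,8S,9S,10R)-8,18-dihydroxy-ent-labda-13(16),14-dien-6-yl acetate
Conditions: HF·pyridine, pyridine, THF, 0 °C → rt
Reagents that add atoms: none
Why: Fluoride cleavage of the primary silyl ether under buffered, non-basic conditions, which avoids acyl shift from O6 to O18, dehydration at C8 and acid-induced reactions of the diene.

## Compound list

1 | 5-chloropent-1-yne | C#CCCCCl | starting material
2 | [(E)-5-chloro-2-methylpent-1-en-1-yl]dimethylalane | ClCCC/C(C)=C/[Al](C)C | intermediate (not isolated)
3 | lithium butyl[(E)-5-chloro-2-methylpent-1-en-1-yl]dimethylaluminate | [Li+].CCCC[Al-](C)(C)/C=C(\C)CCCCl | intermediate (not isolated)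
4 | (E)-6-chloro-3-methylhex-2-en-1-ol | ClCCC/C(C)=C/CO | intermediate
5 | (E)-6-chloro-3-methylhex-2-en-1-yl acetate | ClCCC/C(C)=C/COC(C)=O | intermediate
6 | dimethyl malonate | COC(=O)CC(=O)OC | starting material
7 | dimethyl 2-[(E)-6-acetoxy-4-methylhex-4-en-1-yl]malonate | COC(=O)C(CCC/C(C)=C/COC(C)=O)C(=O)OC | intermediate
8 | 1-chloro-3-(triphenyl-λ5-phosphanylidene)propan-2-one | ClCC(=O)C=P(c1ccccc1)(c1ccccc1)c1ccccc1 | starting material
9 | acetaldehyde | CC=O | starting material
10 | dimethyl 2-[(E)-6-acetoxy-4-methylhex-4-en-1-yl]-2-[2-oxo-3-(triphenyl-λ5-phosphanylidene)propyl]malonate | COC(=O)C(CCC/C(C)=C/COC(C)=O)(CC(=O)C=P(c1ccccc1)(c1ccccc1)c1ccccc1)C(=O)OC | intermediate (not isolated)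
11 | dimethyl 2-[(E)-6-acetoxy-4-methylhex-4-en-1-yl]-2-[(E)-2-oxopent-3-en-1-yl]malonate | COC(=O)C(CCC/C(C)=C/COC(C)=O)(CC(=O)/C=C/C)C(=O)OC | intermediate
12 | dimethyl 2-[(E)-6-acetoxy-4-methylhex-4-en-1-yl]-2-[(1Z,3E)-2-(triisopropylsilyloxy)penta-1,3-dien-1-yl]malonate | C/C=C/C(O[Si](C(C)C)(C(C)C)C(C)C)=C/C(C(=O)OC)(C(=O)OC)CCC/C(C)=C/COC(C)=O | intermediate
13 | dimethyl 2-[(E)-6-hydroxy-4-methylhex-4-en-1-yl]-2-[(1Z,3E)-2-(triisopropylsilyloxy)penta-1,3-dien-1-yl]malonate | C/C=C/C(O[Si](C(C)C)(C(C)C)C(C)C)=C/C(C(=O)OC)(C(=O)OC)CCC/C(C)=C/CO | intermediate
14 | dimethyl 2-[(E)-4-methyl-6-oxohex-4-en-1-yl]-2-[(1Z,3E)-2-(triisopropylsilyloxy)penta-1,3-dien-1-yl]malonate (key-step precursor) | C/C=C/C(O[Si](C(C)C)(C(C)C)C(C)C)=C/C(C(=O)OC)(C(=O)OC)CCC/C(C)=C/C=O | intermediate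
15 | dimethyl (5S,8R,9R,10R)-9-formyl-8,10-dimethyl-6-(triisopropylsilyloxy)-trans-decal-6-ene-4,4-dicarboxylate (H5 anti; C17 methyl and formyl syn to C20; key-step product) | O=C[C@H]1[C@]2(C)CCCC(C(=O)OC)(C(=O)OC)[C@H]2C(O[Si](C(C)C)(C(C)C)C(C)C)=C[C@H]1C | intermediate
16 | 9-ethenyl analogue of 15 (vinyl syn to C20) | C=C[C@H]1[C@]2(C)CCCC(C(=O)OC)(C(=O)OC)[C@H]2C(O[Si](C(C)C)(C(C)C)C(C)C)=C[C@H]1C | intermediate
17 | C18 alcohol: equatorial hydroxymethyl and axial methyl ester (C19) on C4; C6 silyl enol ether; C9 vinyl | C=C[C@H]1[C@]2(C)CCC[C@](C(=O)OC)(CO)[C@H]2C(O[Si](C(C)C)(C(C)C)C(C)C)=C[C@H]1C | intermediate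
18 | C18 triisopropylsilyl ether of 17 | C=C[C@H]1[C@]2(C)CCC[C@](C(=O)OC)(CO[Si](C(C)C)(C(C)C)C(C)C)[C@H]2C(O[Si](C(C)C)(C(C)C)C(C)C)=C[C@H]1C | intermediate
19 | C19 alcohol: axial hydroxymethyl, equatorial silyloxymethyl on C4 | C=C[C@H]1[C@]2(C)CCC[C@](CO)(CO[Si](C(C)C)(C(C)C)C(C)C)[C@H]2C(O[Si](C(C)C)(C(C)C)C(C)C)=C[C@H]1C | intermediate
20 | C19 O-phenyl thionocarbonate of 19 | C=C[C@H]1[C@]2(C)CCC[C@](COC(=S)Oc3ccccc3)(CO[Si](C(C)C)(C(C)C)C(C)C)[C@H]2C(O[Si](C(C)C)(C(C)C)C(C)C)=C[C@H]1C | intermediate
21 | 4-methyl compound: axial C19 methyl, equatorial C18 silyloxymethyl, C6 silyl enol ether, C9 vinyl | C=C[C@H]1[C@]2(C)CCC[C@](C)(CO[Si](C(C)C)(C(C)C)C(C)C)[C@H]2C(O[Si](C(C)C)(C(C)C)C(C)C)=C[C@H]1C | intermediate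
22 | 7-en-6-one (C8 methyl on the alkene, C9 vinyl syn, H5 anti) | C=C[C@H]1[C@]2(C)CCC[C@](C)(CO[Si](C(C)C)(C(C)C)C(C)C)[C@H]2C(=O)C=C1C | intermediate
23 | 7,8-epoxy-6-ketone, epoxide oxygen anti to C20 | C=C[C@H]1[C@]2(C)CCC[C@](C)(CO[Si](C(C)C)(C(C)C)C(C)C)[C@H]2C(=O)[C@@H]3O[C@]13C | intermediate
24 | 8-hydroxy-6-ketone (hydroxyl anti, C17 methyl syn to C20) | C=C[C@H]1[C@]2(C)CCC[C@](C)(CO[Si](C(C)C)(C(C)C)C(C)C)[C@H]2C(=O)C[C@]1(C)O | intermediate (not isolated)
25 | 6,8-diol (both hydroxyls equatorial, anti to C20) | C=C[C@H]1[C@]2(C)CCC[C@](C)(CO[Si](C(C)C)(C(C)C)C(C)C)[C@H]2[C@H](O)C[C@]1(C)O | intermediate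
26 | 6-acetate of 25 | C=C[C@H]1[C@]2(C)CCC[C@](C)(CO[Si](C(C)C)(C(C)C)C(C)C)[C@H]2[C@H](OC(C)=O)C[C@]1(C)O | intermediate
27 | 2-chlorobuta-1,3-diene | C=CC(Cl)=C | starting material
28 | C12 (9-borabicyclo[3.3.1]nonan-9-yl) derivative of 26 | B1(C2CCCC1CCC2)CC[C@H]3[C@]4(C)CCC[C@](C)(CO[Si](C(C)C)(C(C)C)C(C)C)[C@H]4[C@H](OC(C)=O)C[C@]3(C)O | intermediate (not isolated)
29 | 18-O-triisopropylsilyl ether of 30 | C=CC(=C)CC[C@H]1[C@]2(C)CCC[C@](C)(CO[Si](C(C)C)(C(C)C)C(C)C)[C@H]2[C@H](OC(C)=O)C[C@]1(C)O | intermediate
30 | (4S,5S,6R,8S,9S,10R)-8,18-dihydroxy-ent-labda-13(16),14-dien-6-yl acetate; (1R,3S,4S,4aR,8S,8aS)-3-hydroxy-8-(hydroxymethyl)-3,4a,8-trimethyl-4-(3-methylidenepent-4-en-1-yl)decahydronaphthalen-1-yl acetate | C=CC(=C)CC[C@H]1[C@]2(C)CCC[C@](C)(CO)[C@H]2[C@H](OC(C)=O)C[C@]1(C)O | target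

## Step count and least certain steps

Total step count: 20. Longest linear sequence: 20 steps (1 → 30).

**Step 8 (key step, proposed new method).** Most likely failure: low turnover and poor facial selectivity, because a β,β-disubstituted enal binds the bulky boron cation weakly and reacts slowly, so an uncatalysed or proton-catalysed racemic pathway can compete. A second failure mode is loss of the silyl group after the first bond is formed, which would interrupt ring closure. Fallback, from 14: Me2AlCl (1.1 equiv) in CH2Cl2 at −78 → −20 °C. This is the known Lewis-acid-promoted intramolecular cycloaddition of a tethered silyloxydiene enal and should give the same endo, trans-fused adduct as a racemate, that is 15 together with the mirror-image cycloadduct F1. Preparative chromatography on a cellulose-based chiral stationary phase would separate them, and the route is rejoined at 15 at the cost of half the material.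

**Step 5.** Most likely failure: deprotonation at the γ-methyl (C17) instead of the hindered C5 methylene, or loss of geometric control of the enol ether, because the C5 hydrogens are neopentyl-like. Fallback, from 11: methanolysis (K2CO3, MeOH) to the hydroxy enone F2; silylation with Me3SiCl/Et3N to the trimethylsilyl ether F3, used crude; irreversible kinetic deprotonation with LiN(i-Pr)2 in THF at −78 °C, which removes the α′-hydrogen of enones and leaves γ-hydrogens, then i-Pr3SiOTf to the bis-silyl compound F4; K2CO3/MeOH work-up cleaves only the trimethylsilyl ether and returns the route at 13.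

**Step 10.** Most likely failure: insufficient discrimination between the two esters, because the peri enol-ether oxygen erodes the advantage of the equatorial ester, together with over-reduction. Fallback, from 16: LiAlH4 reduces both esters to the 18,19-diol F5; monosilylation with i-Pr3SiOTf (1.0 equiv) and 2,6-lutidine at −78 °C should take the equatorial hydroxymethyl group, the axial one being syn-axial to C20. The differentiation thus moves from a carbonyl addition to an O-silylation one atom further from the ring, and the route is rejoined at 19.

**Step 16.** Most likely failure: slow conjugate addition to the β,β-disubstituted enone, which leaves time for base-mediated removal of the γ-hydrogen at C9 (epimerisation or double-bond migration) and for incomplete facial selectivity. Fallback, from 22: copper-catalysed conjugate borylation (CuCl, NaOt-Bu, a bisphosphine, B2pin2, MeOH, THF) to the tertiary boronate F6, added anti to C20 and open to reinforcement by a chiral ligand. Oxidation with NaBO3·4H2O proceeds with retention and returns the route at 24, which is reduced to 25 with lithium in ammonia and methanol as in the second stage of step 17.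

**Step 17.** Most likely failure: kinetic protonation of the C6 carbanion from the open face (axial alcohol), retro-aldol cleavage of the aldolate on warming, or partial reduction of the vinyl group. Fallback, from 23: SmI2 in THF–MeOH at −78 °C opens the epoxy ketone to 24, which is isolated; NaBH4 in MeOH then gives the axial C6 epimer F7 by attack anti to the axial methyl groups. Redox epimerisation with (η5-C5Ph5)Ru(CO)2Cl and KOt-Bu in toluene at 60 °C (reversible hydrogen transfer) should move the hydroxyl to the equatorial position, because the axial one is syn-axial to two methyl groups. The route is rejoined at 25.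

**Step 19.** Most likely failure: sluggish oxidative addition of the alkenyl chloride, polymerisation of 27 or of the product diene, and hydrolysis of the acetate by the aqueous base. Fallback, from 25 (before acetylation), reversing the polarity of the coupling: 9-BBN-H then NaOH/H2O2 to the triol F8; I2, PPh3, imidazole (primary hydroxyl only) to the iodide F9; copper-catalysed coupling (Li2CuCl4, THF, −20 °C) with excess buta-1,3-dien-2-ylmagnesium chloride F10, made from 27 and magnesium, to the diene diol F11; acetylation (Ac2O, pyridine, DMAP) returns the route at 29.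

## Further compounds

F1 | step 8 | mirror image of cycloadduct 15 | O=C[C@@H]1[C@@]2(C)CCCC(C(=O)OC)(C(=O)OC)[C@@H]2C(O[Si](C(C)C)(C(C)C)C(C)C)=C[C@@H]1C
F2 | step 5 | dimethyl 2-[(E)-6-hydroxy-4-methylhex-4-en-1-yl]-2-[(E)-2-oxopent-3-en-1-yl]malonate | COC(=O)C(CCC/C(C)=C/CO)(CC(=O)/C=C/C)C(=O)OC
F3 | step 5 | trimethylsilyl ether of F2 | COC(=O)C(CCC/C(C)=C/CO[Si](C)(C)C)(CC(=O)/C=C/C)C(=O)OC
F4 | step 5 | trimethylsilyl ether of 13 | C/C=C/C(O[Si](C(C)C)(C(C)C)C(C)C)=C/C(C(=O)OC)(C(=O)OC)CCC/C(C)=C/CO[Si](C)(C)C
F5 | step 10 | 4,4-bis(hydroxymethyl) analogue of 16 (18,19-diol) | C=C[C@H]1[C@]2(C)CCCC(CO)(CO)[C@H]2C(O[Si](C(C)C)(C(C)C)C(C)C)=C[C@H]1C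
F6 | step 16 | 8-(pinacolatoboryl)-6-ketone, boron anti to C20 | C=C[C@H]1[C@]2(C)CCC[C@](C)(CO[Si](C(C)C)(C(C)C)C(C)C)[C@H]2C(=O)C[C@]1(C)B1OC(C)(C)C(C)(C)O1
F7 | step 17 | C6 epimer of 25 (axial C6 hydroxyl) | C=C[C@H]1[C@]2(C)CCC[C@](C)(CO[Si](C(C)C)(C(C)C)C(C)C)[C@H]2[C@@H](O)C[C@]1(C)O
F8 | step 19 | 6,8,12-triol from hydroboration–oxidation of 25 | OCC[C@H]1[C@]2(C)CCC[C@](C)(CO[Si](C(C)C)(C(C)C)C(C)C)[C@H]2[C@H](O)C[C@]1(C)O
F9 | step 19 | 12-iodo-6,8-diol | ICC[C@H]1[C@]2(C)CCC[C@](C)(CO[Si](C(C)C)(C(C)C)C(C)C)[C@H]2[C@H](O)C[C@]1(C)O
F10 | step 19 | buta-1,3-dien-2-ylmagnesium chloride | C=CC(=C)[Mg]Cl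
F11 | step 19 | 6-deacetyl analogue of 29 (diene 6,8-diol) | C=CC(=C)CC[C@H]1[C@]2(C)CCC[C@](C)(CO[Si](C(C)C)(C(C)C)C(C)C)[C@H]2[C@H](O)C[C@]1(C)O
A1 | alternative 1 | trans-fused 7-en-6-one with C9 3-(tert-butyldimethylsilyloxy)propyl chain and C18 triisopropylsilyl ether | CC(C)(C)[Si](C)(C)OCCC[C@H]1[C@]2(C)CCC[C@](C)(CO[Si](C(C)C)(C(C)C)C(C)C)[C@H]2C(=O)C=C1C
A2 | alternative 1 | 1,3-dimethyl-3-[(triisopropylsilyloxy)methyl]cyclohex-1-ene (ring A alkene, configuration as drawn) | CC1=C[C@@](C)(CO[Si](C(C)C)(C(C)C)C(C)C)CCC1
A3 | alternative 1 | 3-[3-(tert-butyldimethylsilyloxy)propyl]pentane-2,4-dione | CC(=O)C(CCCO[Si](C)(C)C(C)(C)C)C(C)=O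
A4 | alternative 2 | bicyclic silyl dienol ether aldehyde with quaternary C10 | O=CC1=C(C)CC(O[Si](C)(C)C(C)(C)C)=C2C(C(=O)OC)(C(=O)OC)CCC[C@@]12C
A5 | alternative 2 | dimethyl 2-[1-(tert-butyldimethylsilyloxy)ethenyl]-3-methylcyclohex-2-ene-1,1-dicarboxylate | C=C(O[Si](C)(C)C(C)(C)C)C1=C(C)CCCC1(C(=O)OC)C(=O)OC
A6 | alternative 2 | but-2-ynal | CC#CC=O
A7 | alternative 3 | bicyclic 18-ol, 6-silyl ether, 8(17)-alkene with C9 3-(4-methoxybenzyloxy)propyl chain | COc1ccc(cc1)COCCC[C@H]2[C@]3(C)CCC[C@](C)(CO)[C@H]3[C@H](O[Si](C)(C)C(C)(C)C)CC2=C
A8 | alternative 3 | open-chain epoxytriene: 2-methyl-2-alkyloxirane (C4/C18), (E)-C5=C10, C6 silyl ether, (E)-C8=C9, terminal 4-methoxybenzyl ether (epoxide configuration immaterial) | COc1ccc(cc1)COCCC/C=C(\C)C[C@@H](O[Si](C)(C)C(C)(C)C)/C=C(\C)CCCC1(C)CO1
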